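**Strategy**

The bicyclic core is unfolded into an open-chain trialdehyde: in the target, C1, C3 and the formyl carbon on C7 all sit at the aldehyde oxidation level, C1 and C3 are 1,5-related through C7a, C4a and C4, and the five-membered ring (C4a, C5, C6, C7, C7a) lacks only the C4a–C7a bond. One amine-buffered operation is meant to close that bond by a vinylogous Michael addition and then the pyran ring (through O2) by cyclodehydration. The precursor is a (Z)-ene-dial, unmasked from a 3-alkylfuran, linked by two methylenes to an (E)-2-alkylidene aldehyde that carries the (S)-acetoxy side chain; dehydrogenation then gives the 10π system.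

Key step: step 10

Remark: ring locants (O2, C1, C3, C4, C4a, C5–C7, C7a) are those of the cyclopenta[c]pyran in 21.

Assumption: the (S)-enantiomer of the phosphoric acid catalyst in step 3 is taken to deliver the allyl group to the Si face of geranial, by analogy with aryl and alkenyl aldehydes; the configuration of 9 would be confirmed (Mosher esters) before it is carried on.

**Route**

Step 1
Reactants: 1 furan-3-carbaldehyde; 2 (triphenylphosphoranylidene)acetaldehyde
Product: 3 (E)-3-(furan-3-yl)prop-2-enal
Conditions: 2 (1.05 equiv), toluene, 80 °C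
Reagents that add atoms: none
Why: Wittig olefination with the formyl-stabilised ylide gives the E-enal under thermodynamic control, and a near-stoichiometric amount of ylide keeps a second homologation of the product in check.

Step 2
Reactants: 3 (E)-3-(furan-3-yl)prop-2-enal
Product: 5 3-(3,3-dimethoxypropyl)furan, via 3-(furan-3-yl)propanal 4 (not isolated)
Conditions: diethyl 2,6-dimethyl-1,4-dihydropyridine-3,5-dicarboxylate (Hantzsch ester, 1.1 equiv), dibenzylammonium trifluoroacetate (10 mol%), THF, rt; then HC(OMe)3, MeOH, PPTS (5 mol%), rt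
Reagents that add atoms: trimethyl orthoformate, COC(OC)OC; methanol, CO
Why: Iminium-catalysed transfer hydrogenation with the Hantzsch ester reduces only the conjugated C=C bond (furan and carbonyl are left alone), and acid-catalysed acetalisation with the orthoformate as water scavenger stores the volatile aldehyde as the acetal that later serves as the electrophile.

Step 3
Reactants: 6 geranial; 7 allylboronic acid pinacol ester
Product: 9 (4S,5E)-6,10-dimethylundeca-1,5,9-trien-4-ol, via borate ester 8 (not isolated)
Conditions: (S)-3,3′-bis(2,4,6-triisopropylphenyl)-1,1′-binaphthyl-2,2′-diyl hydrogen phosphate ((S)-TRIP, 5 mol%), 4 Å MS, toluene, −30 °C; aqueous NaHCO3 work-up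
Reagents that add atoms: none
Why: Asymmetric allylboration catalysed by a chiral phosphoric acid proceeds through a chair-like six-membered transition state in which the catalyst holds the boronate oxygen and the formyl hydrogen, and the (S)-catalyst is chosen so that the allyl group is delivered to the Si face of the aldehyde, which sets the (S)-carbinol centre without touching the E-alkene.

Step 4
Reactants: 9 (4S,5E)-6,10-dimethylundeca-1,5,9-trien-4-ol
Product: 10 (4S,5E)-6,10-dimethylundeca-1,5,9-trien-4-yl acetate
Conditions: Ac2O, pyridine, DMAP (5 mol%), CH2Cl2, 0 °C to rt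
Reagents that add atoms: acetic anhydride, CC(=O)OC(C)=O
Why: DMAP-catalysed O-acylation does not break the C–O bond, so the (S) configuration is retained.

Step 5
Reactants: 10 (4S,5E)-6,10-dimethylundeca-1,5,9-trien-4-yl acetate
Product: 12 (4S,5E)-1-hydroxy-6,10-dimethylundeca-5,9-dien-4-yl acetate, via alkylborane 11 (not isolated)
Conditions: 9-BBN (1.2 equiv), THF, 0 °C to rt; then NaBO3·4H2O, THF/H2O, rt
Reagents that add atoms: sodium perborate (NaBO3·4H2O), [Na+].[O-]OB=O
Why: Hydroboration–oxidation with the bulky 9-BBN is anti-Markovnikov and selective for the monosubstituted alkene over the two trisubstituted ones, and perborate oxidises the C–B bond at near-neutral pH, where the acetate neither hydrolyses nor migrates.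

Step 6
Reactants: 12 (4S,5E)-1-hydroxy-6,10-dimethylundeca-5,9-dien-4-yl acetate
Product: 13 (4S,5E)-6,10-dimethyl-1-oxoundeca-5,9-dien-4-yl acetate
Conditions: Dess–Martin periodinane (1.2 equiv), CH2Cl2, 0 °C to rt
Reagents that add atoms: none
Why: Dess–Martin oxidation stops cleanly at the aldehyde under neutral conditions that leave the allylic acetate, the alkenes and the remote stereocentre untouched.

Step 7
Reactants: 13 (4S,5E)-6,10-dimethyl-1-oxoundeca-5,9-dien-4-yl acetate
Product: 14 (1Z,4S,5E)-1-[(tert-butyldimethylsilyl)oxy]-6,10-dimethylundeca-1,5,9-trien-4-yl acetate (Z enol ether expected to predominate)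
Conditions: TBSOTf (1.2 equiv), Et3N (2 equiv), CH2Cl2, −78 to 0 °C
Reagents that add atoms: tert-butyldimethylsilyl trifluoromethanesulfonate, CC(C)(C)[Si](C)(C)OS(=O)(=O)C(F)(F)F
Why: Silyl enol ether formation by soft enolisation (O-silylation of the aldehyde, then deprotonation by the amine) is fast at low temperature and does not enolise the acetate, and either enol ether geometry leads to the same product in step 8.

Step 8
Reactants: 14 (1Z,4S,5E)-1-[(tert-butyldimethylsilyl)oxy]-6,10-dimethylundeca-1,5,9-trien-4-yl acetate; 5 3-(3,3-dimethoxypropyl)furan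
Product: 16 (3E,6S,7E)-4-formyl-1-(furan-3-yl)-8,12-dimethyltrideca-3,7,11-trien-6-yl acetate, via β-methoxy aldehyde 15 (not isolated)
Conditions: TMSOTf (10 mol%), CH2Cl2, −78 °C; then DBU (2 equiv), −78 °C to rt
Reagents that add atoms: none
Why: In this Mukaiyama aldol addition the acetal is the only source of the electrophile (an oxocarbenium ion) and the enol silane the only nucleophile, so the two enolisable aldehyde partners cannot exchange roles, and E1cB loss of methanol with DBU then gives the thermodynamically favoured E-configured 2-alkylidene aldehyde.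

Step 9
Reactants: 16 (3E,6S,7E)-4-formyl-1-(furan-3-yl)-8,12-dimethyltrideca-3,7,11-trien-6-yl acetate
Product: 18 (2Z,6E,9S,10E)-3,7-diformyl-11,15-dimethyl-1-oxohexadeca-2,6,10,14-tetraen-9-yl acetate, via furan endoperoxide 17 (not isolated)
Conditions: O2, visible light, tetraphenylporphyrin (1 mol%), CH2Cl2, −78 °C; then Me2S (5 equiv), −78 to 0 °C; crude product used at once
Reagents that add atoms: dioxygen (as singlet oxygen), O=O
Why: [4+2] Cycloaddition of singlet oxygen to the furan, which at −78 °C should run well ahead of the ene reaction at the trisubstituted alkenes, followed by reduction of the O–O bond by the sulfide, opens the ring to the Z-ene-dial with both new carbonyl groups at the aldehyde level.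

Step 10
Reactants: 18 (2Z,6E,9S,10E)-3,7-diformyl-11,15-dimethyl-1-oxohexadeca-2,6,10,14-tetraen-9-yl acetate
Product: 20 (2S,3E)-1-(7-formyl-4a,5-dihydrocyclopenta[c]pyran-4-yl)-4,8-dimethylnona-3,7-dien-2-yl acetate (both C4a epimers), via cyclopentene trialdehyde 19 (not isolated)
Conditions: piperidinium acetate (30 mol%), 4 Å MS, toluene (0.01 M), 0 °C to rt
Reagents that add atoms: none
Why: Proposed new method: piperidine condenses with the unhindered C1 aldehyde of the ene-dial and loss of a C6 proton gives a dienamine (without the amine, the dienolate) whose α-carbon C7a adds to the β-carbon C4a of the tethered 2-alkylidene aldehyde, which leaves C6=C7 conjugated with the C7 formyl group in trialdehyde 19; the enol oxygen of the C1 aldehyde then adds to the C3 aldehyde and loss of water gives the C1=C7a and C3=C4 enol ethers. The closest known reactions are the secondary-amine-mediated cyclisation of 2,6-dienedials of the 8-oxogeranial type (dienamine Michael addition) and the cyclodehydration of 1,5-dialdehydes to 4H-pyrans, but an ene-dial has not been used as the dienamine donor and the two events have not been run as one cascade on such a substrate. The cyclopentene closes 5-exo-trig (C7a onto C4a) and the pyran 6-exo-trig (O2 onto C3). The only new stereocentre, C4a, is left uncontrolled because it becomes sp2 in step 11, and the acetoxy-bearing centre is remote and not epimerisable. The step needs bond formation from C7a and not C6, the ene-dial and not the α-branched enal as donor, and closure of the 1,5- and not the 1,4-dialdehyde pair: C6 attack would give a cyclopropane, the C3 enal condenses with the amine more slowly and could only react through C4 to build a quaternary centre, and the saturated C3 aldehyde of 19 is more electrophilic than the conjugated C7 formyl group and leads to a six-membered vinylogous formate, while buffering and high dilution hold back furan formation and oligomerisation.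

Step 11
Reactants: 20 (2S,3E)-1-(7-formyl-4a,5-dihydrocyclopenta[c]pyran-4-yl)-4,8-dimethylnona-3,7-dien-2-yl acetate
Product: 21 (2S,3E)-1-(7-formylcyclopenta[c]pyran-4-yl)-4,8-dimethylnona-3,7-dien-2-yl acetate
Conditions: DDQ (1.1 equiv), CH2Cl2, 0 °C
Reagents that add atoms: none
Why: Dehydrogenation with DDQ starts by abstraction of the doubly allylic hydride at C4a to give a cation stabilised as a pyrylium ion by O2, and loss of a C5 proton then gives the aromatic 10π cyclopenta[c]pyran without touching the acetoxy-bearing centre.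

**Compound list**

1 | furan-3-carbaldehyde | O=Cc1ccoc1 | starting material
2 | (triphenylphosphoranylidene)acetaldehyde | O=CC=P(c1ccccc1)(c1ccccc1)c1ccccc1 | starting material
3 | (E)-3-(furan-3-yl)prop-2-enal | O=C/C=C/c1ccoc1 | intermediate
4 | 3-(furan-3-yl)propanal | O=CCCc1ccoc1 | intermediate
5 | 3-(3,3-dimethoxypropyl)furan | COC(OC)CCc1ccoc1 | intermediate
6 | geranial, (2E)-3,7-dimethylocta-2,6-dienal | CC(C)=CCC/C(C)=C/C=O | starting material
7 | allylboronic acid pinacol ester, 4,4,5,5-tetramethyl-2-(prop-2-en-1-yl)-1,3,2-dioxaborolane | C=CCB1OC(C)(C)C(C)(C)O1 | starting material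
8 | 2-{[(4S,5E)-6,10-dimethylundeca-1,5,9-trien-4-yl]oxy}-4,4,5,5-tetramethyl-1,3,2-dioxaborolane | C=CC[C@H](OB1OC(C)(C)C(C)(C)O1)/C=C(\C)CCC=C(C)C | intermediate
9 | (4S,5E)-6,10-dimethylundeca-1,5,9-trien-4-ol | C=CC[C@H](O)/C=C(\C)CCC=C(C)C | intermediate
10 | (4S,5E)-6,10-dimethylundeca-1,5,9-trien-4-yl acetate | C=CC[C@H](OC(C)=O)/C=C(\C)CCC=C(C)C | intermediate
11 | (4S,5E)-1-(9-borabicyclo[3.3.1]nonan-9-yl)-6,10-dimethylundeca-5,9-dien-4-yl acetate | B1(CCC[C@H](OC(C)=O)/C=C(\C)CCC=C(C)C)C2CCCC1CCC2 | intermediate
12 | (4S,5E)-1-hydroxy-6,10-dimethylundeca-5,9-dien-4-yl acetate | OCCC[C@H](OC(C)=O)/C=C(\C)CCC=C(C)C | intermediate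
13 | (4S,5E)-6,10-dimethyl-1-oxoundeca-5,9-dien-4-yl acetate | O=CCC[C@H](OC(C)=O)/C=C(\C)CCC=C(C)C | intermediate
14 | (1Z,4S,5E)-1-[(tert-butyldimethylsilyl)oxy]-6,10-dimethylundeca-1,5,9-trien-4-yl acetate | CC(C)(C)[Si](C)(C)O/C=C\C[C@H](OC(C)=O)/C=C(\C)CCC=C(C)C | intermediate
15 | (6S,7E)-4-formyl-1-(furan-3-yl)-3-methoxy-8,12-dimethyltrideca-7,11-dien-6-yl acetate (diastereomers at C3 and C4) | COC(CCc1ccoc1)C(C=O)C[C@H](OC(C)=O)/C=C(\C)CCC=C(C)C | intermediate
16 | (3E,6S,7E)-4-formyl-1-(furan-3-yl)-8,12-dimethyltrideca-3,7,11-trien-6-yl acetate | O=C/C(C[C@H](OC(C)=O)/C=C(\C)CCC=C(C)C)=C/CCc1ccoc1 | intermediate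
17 | (3E,6S,7E)-4-formyl-8,12-dimethyl-1-(2,3,7-trioxabicyclo[2.2.1]hept-5-en-5-yl)trideca-3,7,11-trien-6-yl acetate (bridgehead diastereomers) | O=C/C(C[C@H](OC(C)=O)/C=C(\C)CCC=C(C)C)=C/CCC1=CC2OOC1O2 | intermediate
18 | (2Z,6E,9S,10E)-3,7-diformyl-11,15-dimethyl-1-oxohexadeca-2,6,10,14-tetraen-9-yl acetate | O=C/C=C(C=O)/CC/C=C(C=O)\C[C@H](OC(C)=O)/C=C(\C)CCC=C(C)C | intermediate
19 | (4S,5E)-2-(2,3-diformylcyclopent-3-en-1-yl)-6,10-dimethyl-1-oxoundeca-5,9-dien-4-yl acetate (diastereomers at the three new sp3 centres) | O=CC1C(C=O)=CCC1C(C=O)C[C@H](OC(C)=O)/C=C(\C)CCC=C(C)C | intermediate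
20 | (2S,3E)-1-(7-formyl-4a,5-dihydrocyclopenta[c]pyran-4-yl)-4,8-dimethylnona-3,7-dien-2-yl acetate (both C4a epimers) | CC(=O)O[C@H](/C=C(\C)CCC=C(C)C)CC1=COC=C2C(C=O)=CCC12 | intermediate
21 | (2S,3E)-1-(7-formylcyclopenta[c]pyran-4-yl)-4,8-dimethylnona-3,7-dien-2-yl acetate | CC(=O)O[C@H](/C=C(\C)CCC=C(C)C)Cc1cocc2c(C=O)ccc1-2 | target

**Step count**

Total: 11 steps. Longest linear sequence: 9 steps (6 to 21, steps 3–11); the furan fragment (steps 1–2) joins in step 8.

**Steps most likely to fail**

Step 10 (the cascade, the one step without direct precedent). The ene-dial may be lost to amine addition and oligomerisation before the C7a–C4a bond forms. The α-branched enal may take the donor role. The 1,4-related aldehydes (C1 and the C7 formyl carbon) may condense to a furan faster than the 1,5-pair closes to the pyran. The fallback runs from 14 to 21 and uses known reaction types only: the second carbonyl of the donor is left out during ring formation and put in last. Pent-4-enal is converted into 5,5-dimethoxypent-1-ene F1 (HC(OMe)3, MeOH, PPTS). F1 replaces 5 under the conditions of step 8 and gives, through the β-methoxy aldehyde (8S,9E)-6-formyl-5-methoxy-10,14-dimethylpentadeca-1,9,13-trien-8-yl acetate F2, the enal (5E,8S,9E)-6-formyl-10,14-dimethylpentadeca-1,5,9,13-tetraen-8-yl acetate F3. Cross-metathesis of its terminal alkene with crotonaldehyde (second-generation Hoveyda–Grubbs catalyst, RuCl2(H2IMes)(=CH-C6H4-2-OiPr), CH2Cl2, 40 °C) gives the dienedial (2E,6E,9S,10E)-7-formyl-11,15-dimethyl-1-oxohexadeca-2,6,10,14-tetraen-9-yl acetate F4. This is the substrate type for which the amine-mediated cyclisation is established: piperidinium acetate should give (4S,5E)-2-(2-formylcyclopent-3-en-1-yl)-6,10-dimethyl-1-oxoundeca-5,9-dien-4-yl acetate F5. PPTS with molecular sieves dehydrates this 1,5-dialdehyde to (2S,3E)-1-(4a,5-dihydrocyclopenta[c]pyran-4-yl)-4,8-dimethylnona-3,7-dien-2-yl acetate F6. DDQ gives the pseudoazulene (2S,3E)-1-(cyclopenta[c]pyran-4-yl)-4,8-dimethylnona-3,7-dien-2-yl acetate F7. Vilsmeier–Haack formylation with (chloromethylene)dimethyliminium chloride is expected mainly at C7, the five-ring position remote from the C4 side chain, with any C5 isomer to be separated. It gives N-{[4-((2S,3E)-2-acetoxy-4,8-dimethylnona-3,7-dien-1-yl)cyclopenta[c]pyran-7-yl]methylidene}-N-methylmethanaminium chloride F8, and hydrolysis with aqueous NaOAc returns to the route at 21.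

Step 8. The Lewis acid may ionise the allylic acetate, the furan may attack the oxocarbenium ion in a Friedel–Crafts sense, or the elimination may be incomplete or poorly E-selective. The fallback runs from 13 to 16 and forms the enal C=C bond by olefin metathesis under neutral conditions. Organocatalytic α-methylenation of 13 (aqueous formaldehyde, pyrrolidine and propionic acid, 10 mol% each, iPrOH, 45 °C) gives (4S,5E)-2-formyl-6,10-dimethylundeca-1,5,9-trien-4-yl acetate F9. Aldehyde 4, isolated by stopping step 2 before the acetalisation, gives 3-(but-3-en-1-yl)furan F10 with Ph3P=CH2. Cross-metathesis of F9 with an excess of F10 (second-generation Hoveyda–Grubbs catalyst, RuCl2(H2IMes)(=CH-C6H4-2-OiPr), CH2Cl2, 40 °C) should give the E-trisubstituted enal 16 with loss of ethene; competing metathesis at the prenyl-type alkene is the risk this fallback carries.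

Step 9. Singlet oxygen may undergo the ene reaction at the two trisubstituted alkenes, or the endoperoxide may rearrange before it is reduced. The fallback runs from 16 to 18 and replaces the cycloaddition by an electrophilic 2,5-dimethoxylation and a separate hydrolysis. NBS (1.0 equiv) and NaHCO3 in MeOH at −40 °C should convert the furan, the most nucleophilic π system present, into (3E,6S,7E)-1-(2,5-dimethoxy-2,5-dihydrofuran-3-yl)-4-formyl-8,12-dimethyltrideca-3,7,11-trien-6-yl acetate F11, a bis-acetal that can be purified and stored. Dilute aqueous acetic acid in acetone at rt then releases 18, and this hydrolysis can be run in the flask used for step 10.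

**Further compounds**

F1 | step 10 | 5,5-dimethoxypent-1-ene | C=CCCC(OC)OC
F2 | step 10 | (8S,9E)-6-formyl-5-methoxy-10,14-dimethylpentadeca-1,9,13-trien-8-yl acetate | C=CCCC(OC)C(C=O)C[C@H](OC(C)=O)/C=C(\C)CCC=C(C)C
F3 | step 10 | (5E,8S,9E)-6-formyl-10,14-dimethylpentadeca-1,5,9,13-tetraen-8-yl acetate | C=CCC/C=C(C=O)\C[C@H](OC(C)=O)/C=C(\C)CCC=C(C)C
F4 | step 10 | (2E,6E,9S,10E)-7-formyl-11,15-dimethyl-1-oxohexadeca-2,6,10,14-tetraen-9-yl acetate | O=C/C=C/CC/C=C(C=O)\C[C@H](OC(C)=O)/C=C(\C)CCC=C(C)C
F5 | step 10 | (4S,5E)-2-(2-formylcyclopent-3-en-1-yl)-6,10-dimethyl-1-oxoundeca-5,9-dien-4-yl acetate | O=CC1C=CCC1C(C=O)C[C@H](OC(C)=O)/C=C(\C)CCC=C(C)C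
F6 | step 10 | (2S,3E)-1-(4a,5-dihydrocyclopenta[c]pyran-4-yl)-4,8-dimethylnona-3,7-dien-2-yl acetate | CC(=O)O[C@H](/C=C(\C)CCC=C(C)C)CC1=COC=C2C=CCC12
F7 | step 10 | (2S,3E)-1-(cyclopenta[c]pyran-4-yl)-4,8-dimethylnona-3,7-dien-2-yl acetate | CC(=O)O[C@H](/C=C(\C)CCC=C(C)C)Cc1cocc2cccc1-2
F8 | step 10 | N-{[4-((2S,3E)-2-acetoxy-4,8-dimethylnona-3,7-dien-1-yl)cyclopenta[c]pyran-7-yl]methylidene}-N-methylmethanaminium chloride | CC(=O)O[C@H](/C=C(\C)CCC=C(C)C)Cc1cocc2c(C=[N+](C)C)ccc1-2.[Cl-]
F9 | step 8 | (4S,5E)-2-formyl-6,10-dimethylundeca-1,5,9-trien-4-yl acetate | C=C(C=O)C[C@H](OC(C)=O)/C=C(\C)CCC=C(C)C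
F10 | step 8 | 3-(but-3-en-1-yl)furan | C=CCCc1ccoc1
F11 | step 9 | (3E,6S,7E)-1-(2,5-dimethoxy-2,5-dihydrofuran-3-yl)-4-formyl-8,12-dimethyltrideca-3,7,11-trien-6-yl acetate | O=C/C(C[C@H](OC(C)=O)/C=C(\C)CCC=C(C)C)=C/CCC1=CC(OC)OC1OC
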